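**Retrosynthetic overview**
1. The target is a (2S)-flavanone (rings A, C, B) whose ring B is bonded at C3' to C8 of an intact flavone. The last operations free the ring B phenol and turn a C4 methoxy carbon into the C4 ketone.
2. Strategic feature: O1–C2 and C3–C4 of flavanone ring C are cut together. Ring A then arrives as a methoxy ortho-quinone methide (methide carbon = C4, carrying OMe as the masked ketone; oxygen = O1) made from 2,6-dihydroxy-4-methoxybenzaldehyde and trimethyl orthoformate. C2=C3 is a vinyl group on ring B, and a chiral Brønsted acid sets C2.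
3. The ring B styrene comes from a Suzuki coupling (flavone C8–ring B C3') of an 8-iodoflavone with a para-silyloxy vinylphenyl boronate.
4. Fragments: 4',5,7-trimethoxyflavone (C8 iodination as the 5-methyl ether, then chelation-controlled 5-O-demethylation); 3-bromo-4-hydroxybenzaldehyde (silylation, Wittig, borylation); 2,4,6-trihydroxybenzaldehyde (4-O-methylation).
5. Ring order: the flavone rings are bought intact, the biaryl bond is made next, and flavanone ring C is the only ring built, last.

Key step: step 8

Assumption: the sense of induction of the chiral acid cannot be predicted for this new substrate pair; the catalyst enantiomer (both are available from (R)- or (S)-BINOL) that gives the (2S) product is the one used.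
Remark: the biaryl axis carries three ortho substituents and is treated as freely rotating in the target; the silylated intermediates may appear as rotamer mixtures, which has no consequence for the route.

Step 1
Reactants: 1 2,4,6-trihydroxybenzaldehyde
Product: 2 2,6-dihydroxy-4-methoxybenzaldehyde
Conditions: Me2SO4 (1.0 equiv), K2CO3 (1.0 equiv), acetone, 0 °C → rt
Reagents that add atoms: dimethyl sulfate, COS(=O)(=O)OC
Why: Selective Williamson-type O-methylation: the 4-OH (para to the formyl group, not hydrogen-bonded to it) is the most acidic and most accessible hydroxyl, so one equivalent of base and alkylating agent should methylate O4 first; the over-methylated dimethyl ether is the expected by-product and is removed by chromatography.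

Step 2
Reactants: 3 5,7-dimethoxy-2-(4-methoxyphenyl)chromen-4-one (4',5,7-trimethoxyflavone)
Product: 4 8-iodo-5,7-dimethoxy-2-(4-methoxyphenyl)chromen-4-one
Conditions: NIS (1.1 equiv), CF3CO2H (0.3 equiv), MeCN, 0 °C → rt, dark
Reagents that add atoms: N-iodosuccinimide, O=C1CCC(=O)N1I
Why: Electrophilic aromatic iodination: 5,7-dialkoxyflavones are halogenated at C8 (ortho to O1 and the 7-methoxy group, para to the 5-oxygen), whereas a free 5-hydroxyl would steer the electrophile to C6, which is why the iodine is introduced on the 5-O-methyl ether.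

Step 3
Reactants: 4 8-iodo-5,7-dimethoxy-2-(4-methoxyphenyl)chromen-4-one
Product: 6 5-hydroxy-8-iodo-7-methoxy-2-(4-methoxyphenyl)chromen-4-one, via dichloroboron chelate 5 (not isolated)
Conditions: BCl3 (1.5 equiv), CH2Cl2, −78 → 0 °C; then H2O
Reagents that add atoms: none
Why: Chelation-controlled Lewis acid demethylation: BCl3 binds the C4 carbonyl and cleaves only the peri 5-methyl ether through a six-membered boron chelate, which water hydrolyses; the 7- and 4'-methyl ethers and the aryl iodide are not touched.

Step 4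
Reactants: 7 3-bromo-4-hydroxybenzaldehyde
Product: 8 3-bromo-4-(triisopropylsilyloxy)benzaldehyde
Conditions: TIPSCl (1.2 equiv), imidazole (2.5 equiv), DMF, rt
Reagents that add atoms: chlorotriisopropylsilane, CC(C)[Si](Cl)(C(C)C)C(C)C
Why: Standard imidazole-promoted silylation of a phenol; the bulky silyl ether keeps the oxygen a para donor for the later styrene, withstands acid, and can be removed at the end without base.

Step 5
Reactants: 8 3-bromo-4-(triisopropylsilyloxy)benzaldehyde
Product: 9 (2-bromo-4-vinylphenoxy)triisopropylsilane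
Conditions: Ph3PCH3Br (1.3 equiv), NaN(SiMe3)2 (1.25 equiv), THF, 0 °C; then 8, 0 °C → rt
Reagents that add atoms: methyltriphenylphosphonium bromide, C[P+](c1ccccc1)(c1ccccc1)c1ccccc1.[Br-]
Why: Wittig methylenation of an aryl aldehyde with the preformed non-stabilised ylide; keeping the base slightly below the phosphonium salt leaves no free base to attack the silyl ether, and the aryl bromide is inert.

Step 6
Reactants: 9 (2-bromo-4-vinylphenoxy)triisopropylsilane
Product: 10 triisopropyl[2-(4,4,5,5-tetramethyl-1,3,2-dioxaborolan-2-yl)-4-vinylphenoxy]silane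
Conditions: B2pin2 (1.3 equiv), PdCl2(dppf) (5 mol%), KOAc (3 equiv), 1,4-dioxane, 85 °C, BHT (trace)
Reagents that add atoms: bis(pinacolato)diboron, CC1(C)OB(OC1(C)C)B1OC(C)(C)C(C)(C)O1
Why: Miyaura borylation of an aryl bromide; the weak acetate base does not promote Heck-type reaction of the vinyl group or cleavage of the silyl ether, and vinyl-substituted aryl bromides are known substrates.

Step 7
Reactants: 6 5-hydroxy-8-iodo-7-methoxy-2-(4-methoxyphenyl)chromen-4-one; 10 triisopropyl[2-(4,4,5,5-tetramethyl-1,3,2-dioxaborolan-2-yl)-4-vinylphenoxy]silane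
Product: 11 5-hydroxy-7-methoxy-2-(4-methoxyphenyl)-8-[2-(triisopropylsilyloxy)-5-vinylphenyl]chromen-4-one
Conditions: Pd(OAc)2 (5 mol%), SPhos (10 mol%), K3PO4 (3 equiv), toluene/H2O (10:1), 80 °C, BHT (trace)
Reagents that add atoms: none
Why: Suzuki–Miyaura coupling: the C8–I bond adds oxidatively to zerovalent palladium carrying the bulky biarylphosphine, the boronate transmetalates under phosphate activation, and reductive elimination forms the C8–C3' biaryl bond, the usual way 8-aryl flavones are assembled; the silyl ether is para to a vinyl group, not to a carbonyl, and should tolerate the aqueous phosphate.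

Step 8
Reactants: 2 2,6-dihydroxy-4-methoxybenzaldehyde; 11 5-hydroxy-7-methoxy-2-(4-methoxyphenyl)-8-[2-(triisopropylsilyloxy)-5-vinylphenyl]chromen-4-one; 12 trimethyl orthoformate
Product: 15 5-hydroxy-8-{5-[(2S,4S)-5-hydroxy-4,7-dimethoxychroman-2-yl]-2-(triisopropylsilyloxy)phenyl}-7-methoxy-2-(4-methoxyphenyl)chromen-4-one, via dimethyl acetal 13 (not isolated), via methoxy ortho-quinone methide 14 (not isolated)
Conditions: 2 (1.5 equiv, added slowly), HC(OMe)3 (2 equiv), chiral BINOL-derived N-triflyl imidodiphosphorimidate Brønsted acid (5 mol%), 5 Å molecular sieves, CH2Cl2, −40 → −20 °C; Et3N quench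
Reagents that add atoms: none
Why: Proposed new method: the aldehyde is converted in the flask into acetal 13, which the strong chiral acid ionises to an ortho-hydroxyaryl methoxycarbenium ion (the O-protonated form of quinone methide 14) held in a contact ion pair by the confined chiral anion; the terminal carbon of the para-silyloxystyrene attacks the methide carbon (C3–C4) and the phenolic oxygen traps the benzylic cation that develops (O1–C2). The closest known reactions are the achiral acid-catalysed three-component chroman synthesis from salicylaldehydes, orthoformates and styrenes and the chiral Brønsted acid-catalysed cycloadditions of ortho-quinone methides with electron-rich styrenes; new here is the enantioselective version with an alkoxy quinone methide made from an aldehyde. Ring C closes by an asynchronous inverse-electron-demand hetero-[4+2] cycloaddition, four atoms (O1, C8a, C4a, C4) from ring A and two (C3, C2) from the vinyl group, the second bond forming in the stepwise limit by 6-exo-trig capture of the cation by oxygen. C2 is controlled by the chiral counter-anion, which shields one face of the styrene carbon while oxygen closes onto it; C4 should come out cis to the C2 aryl group from an endo-type arrangement, but it becomes trigonal in step 10, so either C4 epimer serves. The step needs regioselectivity (benzylic carbon to oxygen, secured by the para-silyloxy group that stabilises positive charge at C2), a single quinone methide (secured by the two equivalent hydroxyls of 2, one of which remains as the C5 hydroxyl) and chemoselectivity for the vinyl group over flavone C6 and C3 and over renewed ionisation of the product at C4. That chemoselectivity is secured by the higher nucleophilicity of the styrene, the deactivating chromone carbonyl, low temperature, and the excess of acetal that keeps the acid occupied.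

Step 9
Reactants: 15 5-hydroxy-8-{5-[(2S,4S)-5-hydroxy-4,7-dimethoxychroman-2-yl]-2-(triisopropylsilyloxy)phenyl}-7-methoxy-2-(4-methoxyphenyl)chromen-4-one
Product: 16 5-hydroxy-8-{5-[(2S)-4,5-dihydroxy-7-methoxychroman-2-yl]-2-(triisopropylsilyloxy)phenyl}-7-methoxy-2-(4-methoxyphenyl)chromen-4-one (C4 epimers)
Conditions: 0.05 M HCl, THF/H2O (3:1), 0 °C → rt, dilute; pH 7 phosphate buffer quench
Reagents that add atoms: water, O
Why: Acid-catalysed SN1 solvolysis of a benzylic ether: the C4 cation is stabilised by the ortho hydroxyl, the para methoxy group and O1, so the methyl ether ionises under very dilute acid and water in large excess captures the cation; the O1–C2 bond ionises far less readily, so C2 should be untouched, and the silyl ether is acid-stable.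

Step 10
Reactants: 16 5-hydroxy-8-{5-[(2S)-4,5-dihydroxy-7-methoxychroman-2-yl]-2-(triisopropylsilyloxy)phenyl}-7-methoxy-2-(4-methoxyphenyl)chromen-4-one
Product: 17 5-hydroxy-8-{5-[(2S)-5-hydroxy-7-methoxy-4-oxochroman-2-yl]-2-(triisopropylsilyloxy)phenyl}-7-methoxy-2-(4-methoxyphenyl)chromen-4-one
Conditions: activated MnO2 (20 equiv), CH2Cl2, rt
Reagents that add atoms: none
Why: Heterogeneous MnO2 oxidation of an ortho-hydroxybenzylic alcohol to the aryl ketone under neutral conditions; both C4 epimers converge, and neither the phenols, the silyl ether nor the base-sensitive C2 stereocentre of the new 5-hydroxyflavanone is exposed to acid or base.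

Step 11
Reactants: 17 5-hydroxy-8-{5-[(2S)-5-hydroxy-7-methoxy-4-oxochroman-2-yl]-2-(triisopropylsilyloxy)phenyl}-7-methoxy-2-(4-methoxyphenyl)chromen-4-one
Product: 18 5-hydroxy-8-{2-hydroxy-5-[(2S)-5-hydroxy-7-methoxy-4-oxochroman-2-yl]phenyl}-7-methoxy-2-(4-methoxyphenyl)chromen-4-one
Conditions: HF·pyridine, pyridine, THF, 0 °C → rt (polypropylene vessel); pH 7 buffer work-up
Reagents that add atoms: none
Why: Fluoride cleavage of an aryl silyl ether under buffered, weakly acidic conditions; a free phenoxide para to C2 would open ring C through a quinone methide and racemise the flavanone, and HF·pyridine never generates it.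

**Compound list**
1 | 2,4,6-trihydroxybenzaldehyde | O=Cc1c(O)cc(O)cc1O | starting material
2 | 2,6-dihydroxy-4-methoxybenzaldehyde | COc1cc(O)c(C=O)c(O)c1 | intermediate
3 | 5,7-dimethoxy-2-(4-methoxyphenyl)chromen-4-one | COc1ccc(-c2cc(=O)c3c(OC)cc(OC)cc3o2)cc1 | starting material
4 | 8-iodo-5,7-dimethoxy-2-(4-methoxyphenyl)chromen-4-one | COc1ccc(-c2cc(=O)c3c(OC)cc(OC)c(I)c3o2)cc1 | intermediate
5 | 5-(dichloroboryloxy)-8-iodo-7-methoxy-2-(4-methoxyphenyl)chromen-4-one (boron chelated by the C4 carbonyl) | COc1ccc(-c2cc(=O)c3c(OB(Cl)Cl)cc(OC)c(I)c3o2)cc1 | intermediate (not isolated)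
6 | 5-hydroxy-8-iodo-7-methoxy-2-(4-methoxyphenyl)chromen-4-one | COc1ccc(-c2cc(=O)c3c(O)cc(OC)c(I)c3o2)cc1 | intermediate
7 | 3-bromo-4-hydroxybenzaldehyde | O=Cc1ccc(O)c(Br)c1 | starting material
8 | 3-bromo-4-(triisopropylsilyloxy)benzaldehyde | O=Cc1ccc(O[Si](C(C)C)(C(C)C)C(C)C)c(Br)c1 | intermediate
9 | (2-bromo-4-vinylphenoxy)triisopropylsilane | C=Cc1ccc(O[Si](C(C)C)(C(C)C)C(C)C)c(Br)c1 | intermediate
10 | triisopropyl[2-(4,4,5,5-tetramethyl-1,3,2-dioxaborolan-2-yl)-4-vinylphenoxy]silane | C=Cc1ccc(O[Si](C(C)C)(C(C)C)C(C)C)c(B2OC(C)(C)C(C)(C)O2)c1 | intermediate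
11 | 5-hydroxy-7-methoxy-2-(4-methoxyphenyl)-8-[2-(triisopropylsilyloxy)-5-vinylphenyl]chromen-4-one | COc1ccc(-c2cc(=O)c3c(O)cc(OC)c(-c4cc(C=C)ccc4O[Si](C(C)C)(C(C)C)C(C)C)c3o2)cc1 | intermediate
12 | trimethyl orthoformate | COC(OC)OC | starting material
13 | 2-(dimethoxymethyl)-5-methoxybenzene-1,3-diol | COC(OC)c1c(O)cc(OC)cc1O | intermediate (not isolated)
14 | 3-hydroxy-5-methoxy-2-(methoxymethylidene)cyclohexa-3,5-dien-1-one (reacts as its O-protonated form) | COC=C1C(O)=CC(OC)=CC1=O | intermediate (not isolated)
15 | 5-hydroxy-8-{5-[(2S,4S)-5-hydroxy-4,7-dimethoxychroman-2-yl]-2-(triisopropylsilyloxy)phenyl}-7-methoxy-2-(4-methoxyphenyl)chromen-4-one (2,4-cis) | COc1ccc(-c2cc(=O)c3c(O)cc(OC)c(-c4cc([C@@H]5C[C@H](OC)c6c(O)cc(OC)cc6O5)ccc4O[Si](C(C)C)(C(C)C)C(C)C)c3o2)cc1 | intermediate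
16 | 5-hydroxy-8-{5-[(2S)-4,5-dihydroxy-7-methoxychroman-2-yl]-2-(triisopropylsilyloxy)phenyl}-7-methoxy-2-(4-methoxyphenyl)chromen-4-one (C4 epimers, C4 left open) | COc1ccc(-c2cc(=O)c3c(O)cc(OC)c(-c4cc([C@@H]5CC(O)c6c(O)cc(OC)cc6O5)ccc4O[Si](C(C)C)(C(C)C)C(C)C)c3o2)cc1 | intermediate
17 | 5-hydroxy-8-{5-[(2S)-5-hydroxy-7-methoxy-4-oxochroman-2-yl]-2-(triisopropylsilyloxy)phenyl}-7-methoxy-2-(4-methoxyphenyl)chromen-4-one | COc1ccc(-c2cc(=O)c3c(O)cc(OC)c(-c4cc([C@@H]5CC(=O)c6c(O)cc(OC)cc6O5)ccc4O[Si](C(C)C)(C(C)C)C(C)C)c3o2)cc1 | intermediate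
18 | 5-hydroxy-8-{2-hydroxy-5-[(2S)-5-hydroxy-7-methoxy-4-oxochroman-2-yl]phenyl}-7-methoxy-2-(4-methoxyphenyl)chromen-4-one | COc1ccc(-c2cc(=O)c3c(O)cc(OC)c(-c4cc([C@@H]5CC(=O)c6c(O)cc(OC)cc6O5)ccc4O)c3o2)cc1 | target

**Step count**
Total: 11 steps. Longest linear sequence: 8 steps (steps 4, 5, 6, 7, 8, 9, 10, 11, from 3-bromo-4-hydroxybenzaldehyde).

**Steps most likely to fail**

Step 8 (proposed new method). What may go wrong:
- the strongly stabilised trioxygenated carbenium ion may be too weak an electrophile for the styrene;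
- the acetal may condense with itself;
- the product may ionise again at C4 and react further;
- the chiral anion may not discriminate the faces at C2.

The fallback uses known chemistry, sets out from 11 and returns at 17.
- Lemieux–Johnson cleavage of the vinyl group (OsO4 cat., NaIO4, 2,6-lutidine, dioxane/H2O) gives 3-[5-hydroxy-7-methoxy-2-(4-methoxyphenyl)-4-oxochromen-8-yl]-4-(triisopropylsilyloxy)benzaldehyde F1.
- Commercial 2',6'-dihydroxy-4'-methoxyacetophenone (CC(=O)c1c(O)cc(OC)cc1O) is mono-protected with MOMCl and iPr2NEt to 1-[2-hydroxy-4-methoxy-6-(methoxymethoxy)phenyl]ethanone F2.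
- Claisen–Schmidt condensation of the enolate of F2 (LiN(SiMe3)2, THF, −78 °C → rt) with F1 should give the (E)-chalcone 5-hydroxy-8-{5-[(E)-3-[2-hydroxy-4-methoxy-6-(methoxymethoxy)phenyl]-3-oxoprop-1-enyl]-2-(triisopropylsilyloxy)phenyl}-7-methoxy-2-(4-methoxyphenyl)chromen-4-one F3 with the silyl ether intact.
- Methanolic HCl (THF/MeOH, 50 °C) removes the acetal protecting group to give the 2',6'-dihydroxychalcone 8-{5-[(E)-3-(2,6-dihydroxy-4-methoxyphenyl)-3-oxoprop-1-enyl]-2-(triisopropylsilyloxy)phenyl}-5-hydroxy-7-methoxy-2-(4-methoxyphenyl)chromen-4-one F4, which is not isolated.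
- F4 closes ring C in the same pot by intramolecular oxa-Michael addition to the racemic silylated flavanone 5-hydroxy-8-[5-(5-hydroxy-7-methoxy-4-oxochroman-2-yl)-2-(triisopropylsilyloxy)phenyl]-7-methoxy-2-(4-methoxyphenyl)chromen-4-one F5.
- Preparative HPLC on an amylose tris(3,5-dimethylphenylcarbamate) stationary phase separates the enantiomers, and the (2S) enantiomer is 17.

Step 9. What may go wrong: the C4 cation may lose the C3 proton (flav-3-ene formation) or alkylate an electron-rich ring of a second molecule faster than water captures it. The fallback sets out from 15 and returns at 17, bypassing 16 and step 10. DDQ (1.2 equiv) in CH2Cl2/pH 7 buffer at 0 °C abstracts the C4 hydride next to the methoxy group, the manifold of oxidative cleavage of electron-rich benzyl ethers. Water adds to the oxocarbenium ion and the hemiketal collapses with loss of methanol to the ketone. No compound outside the compound list is made (F0).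

Step 7. What may go wrong: transmetalation onto the doubly ortho-substituted C8–palladium intermediate may be slow, so that protodeboronation of the ortho-silyloxy boronate and Heck-type arylation of its vinyl group take over. The fallback exchanges the roles of the partners; it sets out from 6 and returns at 11.
- Miyaura borylation of 6 (B2pin2, PdCl2(dppf), KOAc, dioxane, 90 °C) gives 5-hydroxy-7-methoxy-2-(4-methoxyphenyl)-8-(4,4,5,5-tetramethyl-1,3,2-dioxaborolan-2-yl)chromen-4-one F6.
- F6 is coupled with bromide 9 (Pd(OAc)2, SPhos, K3PO4, toluene/H2O, 80 °C). Oxidative addition then takes place at the less hindered bromide, and the boron no longer sits next to the bulky silyloxy group.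

**Further compounds**
F1 | step 8 | 3-[5-hydroxy-7-methoxy-2-(4-methoxyphenyl)-4-oxochromen-8-yl]-4-(triisopropylsilyloxy)benzaldehyde | COc1ccc(-c2cc(=O)c3c(O)cc(OC)c(-c4cc(C=O)ccc4O[Si](C(C)C)(C(C)C)C(C)C)c3o2)cc1
F2 | step 8 | 1-[2-hydroxy-4-methoxy-6-(methoxymethoxy)phenyl]ethanone | COCOc1cc(OC)cc(O)c1C(C)=O
F3 | step 8 | 5-hydroxy-8-{5-[(E)-3-[2-hydroxy-4-methoxy-6-(methoxymethoxy)phenyl]-3-oxoprop-1-enyl]-2-(triisopropylsilyloxy)phenyl}-7-methoxy-2-(4-methoxyphenyl)chromen-4-one | COc1ccc(-c2cc(=O)c3c(O)cc(OC)c(-c4cc(/C=C/C(=O)c5c(O)cc(OC)cc5OCOC)ccc4O[Si](C(C)C)(C(C)C)C(C)C)c3o2)cc1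
F4 | step 8 | 8-{5-[(E)-3-(2,6-dihydroxy-4-methoxyphenyl)-3-oxoprop-1-enyl]-2-(triisopropylsilyloxy)phenyl}-5-hydroxy-7-methoxy-2-(4-methoxyphenyl)chromen-4-one | COc1ccc(-c2cc(=O)c3c(O)cc(OC)c(-c4cc(/C=C/C(=O)c5c(O)cc(OC)cc5O)ccc4O[Si](C(C)C)(C(C)C)C(C)C)c3o2)cc1
F5 | step 8 | racemic 5-hydroxy-8-[5-(5-hydroxy-7-methoxy-4-oxochroman-2-yl)-2-(triisopropylsilyloxy)phenyl]-7-methoxy-2-(4-methoxyphenyl)chromen-4-one | COc1ccc(-c2cc(=O)c3c(O)cc(OC)c(-c4cc(C5CC(=O)c6c(O)cc(OC)cc6O5)ccc4O[Si](C(C)C)(C(C)C)C(C)C)c3o2)cc1
F0 | step 9 | none | none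
F6 | step 7 | 5-hydroxy-7-methoxy-2-(4-methoxyphenyl)-8-(4,4,5,5-tetramethyl-1,3,2-dioxaborolan-2-yl)chromen-4-one | COc1ccc(-c2cc(=O)c3c(O)cc(OC)c(B4OC(C)(C)C(C)(C)O4)c3o2)cc1
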